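Ring A is a 2,6-dimethoxyphenyl ring whose C1 oxygen is an ether to the secondary, methyl-bearing carbon C2' of the link to ring B. Its adjacent oxygenated carbons C2, C1 and C6 are read as carbonyl, alkoxy-bearing carbon and carbonyl of a 2-alkoxycyclohexane-1,3-dione, so the hindered aryl–O–CH bond starts life as an ordinary alkyl ether.
Late disconnections: the (E)-propenyl group at ring A C4 (Suzuki coupling after sterically governed C–H borylation); the acetate and the C7 carbinol (chelate-controlled ketone reduction); C7–ring C (aryl Grignard on a Weinreb amide); C8–O (Mitsunobu inversion of ethyl (S)-lactate by the ring B phenol).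
Ring A comes from the dione by enol methylation, dehydrogenation and methylation; the dione comes from dimethyl malonate and an alkoxymethyl vinyl ketone by Michael addition and Claisen closure, with loss of one ester carbon.
The enone comes from vinyl Grignard addition to the Weinreb amide of an alkoxyacetic acid, made by O-alkylation of the (R)-alcohol from (R)-propylene oxide and the Grignard reagent of benzylated 4-bromo-2,6-dimethoxyphenol.
Ring order: ring B is bought, ring A is closed in step 6 and aromatised in step 8, ring C is bought and joined in step 13.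

Key step: step 6

Remark: the SMILES is read as (R) at C2' and (1S,2R), i.e. erythro, at C7 (acetoxy-bearing benzylic carbon) and C8 (its methyl-bearing neighbour); C8 is therefore taken from ethyl (S)-lactate with inversion and C7 is set by reduction, so no racemic bromoketone is used.

Step 1
Reactants: 1 (4-bromo-2,6-dimethoxyphenol)
Product: 2 benzyl ether 2-(benzyloxy)-5-bromo-1,3-dimethoxybenzene
Conditions: BnBr, K2CO3, DMF, rt
Reagents that add atoms: benzyl bromide BrCc1ccccc1
Why: Williamson O-benzylation of the phenoxide; the benzyl ether should survive the Grignard, alkoxide, hydroxide and amide-base steps ahead and leaves later by hydrogenolysis.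

Step 2
Reactants: 2 (benzyl ether); 3 ((R)-propylene oxide)
Product: 5 alcohol (2R)-1-[4-(benzyloxy)-3,5-dimethoxyphenyl]propan-2-ol, via aryl Grignard reagent 4 (not isolated)
Conditions: Mg, THF, reflux; then CuI (10 mol%), (R)-propylene oxide, −30 → 0 °C; aq. NH4Cl
Reagents that add atoms: none
Why: Magnesium insertion followed by CuI-catalysed Grignard opening of the epoxide at its unsubstituted carbon (SN2) leaves the carbinol centre of the epoxide untouched, so the (R) configuration is carried over from the chiral pool.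

Step 3
Reactants: 5 (alcohol); 6 (bromoacetic acid)
Product: 7 acid {[(2R)-1-(4-(benzyloxy)-3,5-dimethoxyphenyl)propan-2-yl]oxy}acetic acid
Conditions: NaH (3 equiv), THF, 0 °C; BrCH2CO2H, 0 → 60 °C; then aq. HCl
Reagents that add atoms: none
Why: Williamson etherification of the secondary alkoxide at the primary carbon of sodium bromoacetate, whose carboxylate can neither enolise nor be acylated; only the O–H bond of 5 reacts, so the stereocentre is retained.

Step 4
Reactants: 7 (acid)
Product: 9 Weinreb amide N-methoxy-N-methyl-2-{[(2R)-1-(4-(benzyloxy)-3,5-dimethoxyphenyl)propan-2-yl]oxy}acetamide, via acyl imidazole 8 (not isolated)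
Conditions: CDI, CH2Cl2, rt; then MeNHOMe·HCl, rt
Reagents that add atoms: N,O-dimethylhydroxylamine hydrochloride CNOC.Cl
Why: Carboxyl activation as the acyl imidazole and aminolysis (Weinreb amide formation) under near-neutral conditions that touch nothing else in the molecule.

Step 5
Reactants: 9 (Weinreb amide); 10 (vinylmagnesium bromide)
Product: 11 enone 1-{[(2R)-1-(4-(benzyloxy)-3,5-dimethoxyphenyl)propan-2-yl]oxy}but-3-en-2-one
Conditions: CH2=CHMgBr (1.5 equiv), THF, −78 → −20 °C; inverse quench into cold 1 M HCl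
Reagents that add atoms: none
Why: Weinreb ketone synthesis, in which the magnesium chelate stops at mono-addition; the acidic inverse quench keeps the released N,O-dimethylhydroxylamine protonated so that it cannot add to the vinyl ketone, which is used at once.

Step 6
Reactants: 11 (enone); 12 (dimethyl malonate)
Product: 16 dione 3-hydroxy-2-{[(2R)-1-(4-(benzyloxy)-3,5-dimethoxyphenyl)propan-2-yl]oxy}cyclohex-2-en-1-one (enol form of the 2-alkoxycyclohexane-1,3-dione), via Michael adduct 13 (not isolated), via cyclised keto ester 14 (not isolated), via keto acid 15 (not isolated)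
Conditions: CH2(CO2Me)2 (1.5 equiv), NaOMe (2.5 equiv), MeOH, 0 °C (slow addition of 11), then reflux; 2 M aq. NaOH, reflux; HCl to pH 2, 70 °C
Reagents that add atoms: none
Why: Sodiomalonate adds to the vinyl ketone (Michael addition) to give 13; methoxide then equilibrates the ketone enolates, and the one at the alkoxy-bearing carbon acylates on a malonate ester (Claisen condensation of the Dieckmann type) to give 14, whose saponification to 15 and decarboxylation on acidification leave dione 16. The closest known reaction is the malonate–enone annulation that turns mesityl oxide into dimedone. The one ring formed, the future ring A, closes by a 6-(enolendo)-exo-trig acylation. No stereocentre is created, because C2 of the dione is enolised, and the (R) centre of the side chain bears no acidic hydrogen and is untouched. The step needs mono-addition and regioselective acylation: excess malonate and slow addition of 11 hold back a second Michael addition and enone polymerisation, ring size fixes the regiochemistry because the other ketone enolate could only close a four-membered ring, and the stabilised enolate of the product dione pulls the equilibria forward.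

Step 7
Reactants: 16 (dione)
Product: 17 vinylogous ester 2-{[(2R)-1-(4-(benzyloxy)-3,5-dimethoxyphenyl)propan-2-yl]oxy}-3-methoxycyclohex-2-en-1-one
Conditions: HC(OMe)3, TsOH·H2O (cat.), MeOH, rt
Reagents that add atoms: trimethyl orthoformate COC(OC)OC; methanol CO
Why: Acid-catalysed enol etherification of a cyclic 1,3-dione; the two carbonyl groups are equivalent about the C2–C5 axis, so a single enol ether should form.

Step 8
Reactants: 17 (vinylogous ester)
Product: 20 phenol 2-{[(2R)-1-(4-(benzyloxy)-3,5-dimethoxyphenyl)propan-2-yl]oxy}-3-methoxyphenol, via silyl dienol ether 18 (not isolated), via cyclohexadienone 19 (not isolated)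
Conditions: LiN(iPr)2, THF, −78 °C; Me3SiCl; then Pd(OAc)2 (1.1 equiv), MeCN, rt
Reagents that add atoms: none
Why: Kinetic deprotonation of the vinylogous ester at C6 and silylation give dienol ether 18, whose Saegusa–Ito oxidation (palladium enolate, β-hydride elimination) gives cyclohexa-2,5-dienone 19, the keto tautomer of phenol 20, which aromatises spontaneously.

Step 9
Reactants: 20 (phenol)
Product: 21 ether 2-{[(2R)-1-(4-(benzyloxy)-3,5-dimethoxyphenyl)propan-2-yl]oxy}-1,3-dimethoxybenzene
Conditions: MeI, K2CO3, acetone, reflux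
Reagents that add atoms: iodomethane CI
Why: Williamson methylation of the phenoxide completes the 2,6-dimethoxyphenyl ether pattern of ring A.

Step 10
Reactants: 21 (benzyl ether)
Product: 22 phenol 4-[(2R)-2-(2,6-dimethoxyphenoxy)propyl]-2,6-dimethoxyphenol
Conditions: H2 (1 atm), Pd/C (10%), EtOAc/EtOH, rt
Reagents that add atoms: none
Why: Hydrogenolysis of the benzyl aryl ether; the homobenzylic alkyl aryl ether and the arenes are inert under these conditions.

Step 11
Reactants: 22 (phenol); 23 (ethyl (S)-lactate)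
Product: 24 ester ethyl (2R)-2-{4-[(2R)-2-(2,6-dimethoxyphenoxy)propyl]-2,6-dimethoxyphenoxy}propanoate
Conditions: PPh3, DIAD, THF, 0 °C → rt
Reagents that add atoms: none
Why: Mitsunobu etherification, in which the phenoxide displaces the phosphonium-activated lactate hydroxyl by SN2 with inversion and so sets C8 as (R); the adjacent ester accelerates the displacement and offsets the two ortho methoxy groups of the phenol.

Step 12
Reactants: 24 (ester)
Product: 25 Weinreb amide (2R)-2-{4-[(2R)-2-(2,6-dimethoxyphenoxy)propyl]-2,6-dimethoxyphenoxy}-N-methoxy-N-methylpropanamide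
Conditions: MeNHOMe·HCl, iPrMgCl, THF, −20 → 0 °C
Reagents that add atoms: N,O-dimethylhydroxylamine hydrochloride CNOC.Cl
Why: Direct aminolysis of the ester by the chloromagnesium amide of N,O-dimethylhydroxylamine made in the flask; this weakly basic reagent at low temperature should not epimerise C8.

Step 13
Reactants: 25 (Weinreb amide); 26 ((3,4,5-trimethoxyphenyl)magnesium bromide)
Product: 27 ketone (2R)-2-{4-[(2R)-2-(2,6-dimethoxyphenoxy)propyl]-2,6-dimethoxyphenoxy}-1-(3,4,5-trimethoxyphenyl)propan-1-one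
Conditions: ArMgBr (0.5 M in THF, 1.5 equiv), THF, −40 → 0 °C; cold aq. NH4Cl
Reagents that add atoms: none
Why: Weinreb ketone synthesis; the chelated tetrahedral intermediate prevents over-addition and keeps the carbonyl masked until the cold quench, which protects the base-sensitive α-aryloxy centre C8, and the ketone is reduced without delay.

Step 14
Reactants: 27 (ketone)
Product: 28 alcohol (1S,2R)-2-{4-[(2R)-2-(2,6-dimethoxyphenoxy)propyl]-2,6-dimethoxyphenoxy}-1-(3,4,5-trimethoxyphenyl)propan-1-ol
Conditions: Zn(BH4)2, Et2O/CH2Cl2, −40 → 0 °C; aq. NH4Cl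
Reagents that add atoms: none
Why: Chelation-controlled hydride reduction (Cram chelate model): zinc bridges the carbonyl oxygen and the aryloxy oxygen on C8, hydride enters from the side of the C8 hydrogen and not of its methyl group, and the anti (erythro) alcohol with (1S) next to the fixed (2R) centre should result under non-basic conditions that do not epimerise C8.

Step 15
Reactants: 28 (alcohol)
Product: 29 acetate (1S,2R)-2-{4-[(2R)-2-(2,6-dimethoxyphenoxy)propyl]-2,6-dimethoxyphenoxy}-1-(3,4,5-trimethoxyphenyl)propyl acetate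
Conditions: Ac2O, pyridine, DMAP (cat.), CH2Cl2, 0 °C → rt
Reagents that add atoms: acetic anhydride CC(=O)OC(C)=O
Why: DMAP-catalysed O-acylation of the secondary alcohol, which breaks no bond at C7 and therefore retains its configuration.

Step 16
Reactants: 29 (acetate)
Product: 30 boronate (1S,2R)-2-{4-[(2R)-2-(2,6-dimethoxy-4-(4,4,5,5-tetramethyl-1,3,2-dioxaborolan-2-yl)phenoxy)propyl]-2,6-dimethoxyphenoxy}-1-(3,4,5-trimethoxyphenyl)propyl acetate
Conditions: B2pin2 (1.0 equiv), [Ir(OMe)(cod)]2 (2.5 mol%), 4,4'-di-tert-butyl-2,2'-bipyridine (5 mol%), THF, 80 °C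
Reagents that add atoms: bis(pinacolato)diboron CC1(C)OB(OC1(C)C)B1OC(C)(C)C(C)(C)O1
Why: Iridium-catalysed aromatic C–H borylation is governed by sterics, and the C4 hydrogen of ring A is the only aryl hydrogen in 29 without an ortho substituent, every other one lying next to a methoxy group or a carbon substituent.

Step 17
Reactants: 30 (boronate); 31 ((E)-1-bromoprop-1-ene)
Product: 32 target (1S,2R)-2-{4-[(2R)-2-{2,6-dimethoxy-4-[(E)-prop-1-en-1-yl]phenoxy}propyl]-2,6-dimethoxyphenoxy}-1-(3,4,5-trimethoxyphenyl)propyl acetate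
Conditions: (E)-1-bromoprop-1-ene (3 equiv), PdCl2(dppf) (5 mol%), K3PO4, dioxane with a little H2O, 60 °C, sealed tube
Reagents that add atoms: none
Why: Suzuki–Miyaura coupling, in which oxidative addition of the alkenyl bromide and reductive elimination both proceed with retention, so the (E) geometry is carried over; phosphate at moderate temperature should spare the acetate.

Compound list
1 | 4-bromo-2,6-dimethoxyphenol | COc1cc(Br)cc(OC)c1O | starting material
2 | 2-(benzyloxy)-5-bromo-1,3-dimethoxybenzene | COc1cc(Br)cc(OC)c1OCc1ccccc1 | intermediate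
3 | (R)-propylene oxide | C[C@@H]1CO1 | starting material
4 | [4-(benzyloxy)-3,5-dimethoxyphenyl]magnesium bromide | COc1cc([Mg]Br)cc(OC)c1OCc1ccccc1 | intermediate
5 | (2R)-1-[4-(benzyloxy)-3,5-dimethoxyphenyl]propan-2-ol | C[C@@H](O)Cc1cc(OC)c(OCc2ccccc2)c(OC)c1 | intermediate
6 | bromoacetic acid | OC(=O)CBr | starting material
7 | {[(2R)-1-(4-(benzyloxy)-3,5-dimethoxyphenyl)propan-2-yl]oxy}acetic acid | OC(=O)CO[C@H](C)Cc1cc(OC)c(OCc2ccccc2)c(OC)c1 | intermediate
8 | 1-(imidazol-1-yl)-2-{[(2R)-1-(4-(benzyloxy)-3,5-dimethoxyphenyl)propan-2-yl]oxy}ethanone | O=C(CO[C@H](C)Cc1cc(OC)c(OCc2ccccc2)c(OC)c1)n1ccnc1 | intermediate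
9 | N-methoxy-N-methyl-2-{[(2R)-1-(4-(benzyloxy)-3,5-dimethoxyphenyl)propan-2-yl]oxy}acetamide | CON(C)C(=O)CO[C@H](C)Cc1cc(OC)c(OCc2ccccc2)c(OC)c1 | intermediate
10 | vinylmagnesium bromide | C=C[Mg]Br | starting material
11 | 1-{[(2R)-1-(4-(benzyloxy)-3,5-dimethoxyphenyl)propan-2-yl]oxy}but-3-en-2-one | C=CC(=O)CO[C@H](C)Cc1cc(OC)c(OCc2ccccc2)c(OC)c1 | intermediate
12 | dimethyl malonate | COC(=O)CC(=O)OC | starting material
13 | dimethyl 2-(4-{[(2R)-1-(4-(benzyloxy)-3,5-dimethoxyphenyl)propan-2-yl]oxy}-3-oxobutyl)malonate | COC(=O)C(CCC(=O)CO[C@H](C)Cc1cc(OC)c(OCc2ccccc2)c(OC)c1)C(=O)OC | intermediate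
14 | methyl 3-{[(2R)-1-(4-(benzyloxy)-3,5-dimethoxyphenyl)propan-2-yl]oxy}-2,4-dioxocyclohexane-1-carboxylate (enolised ring, present as its sodium enolate) | COC(=O)C1CCC(=O)C(O[C@H](C)Cc2cc(OC)c(OCc3ccccc3)c(OC)c2)C1=O | intermediate
15 | 3-{[(2R)-1-(4-(benzyloxy)-3,5-dimethoxyphenyl)propan-2-yl]oxy}-2,4-dioxocyclohexane-1-carboxylic acid | OC(=O)C1CCC(=O)C(O[C@H](C)Cc2cc(OC)c(OCc3ccccc3)c(OC)c2)C1=O | intermediate
16 | 3-hydroxy-2-{[(2R)-1-(4-(benzyloxy)-3,5-dimethoxyphenyl)propan-2-yl]oxy}cyclohex-2-en-1-one | OC1=C(O[C@H](C)Cc2cc(OC)c(OCc3ccccc3)c(OC)c2)C(=O)CCC1 | intermediate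
17 | 2-{[(2R)-1-(4-(benzyloxy)-3,5-dimethoxyphenyl)propan-2-yl]oxy}-3-methoxycyclohex-2-en-1-one | COC1=C(O[C@H](C)Cc2cc(OC)c(OCc3ccccc3)c(OC)c2)C(=O)CCC1 | intermediate
18 | 6-{[(2R)-1-(4-(benzyloxy)-3,5-dimethoxyphenyl)propan-2-yl]oxy}-5-methoxy-1-(trimethylsilyloxy)cyclohexa-1,5-diene | COC1=C(O[C@H](C)Cc2cc(OC)c(OCc3ccccc3)c(OC)c2)C(O[Si](C)(C)C)=CCC1 | intermediate
19 | 2-{[(2R)-1-(4-(benzyloxy)-3,5-dimethoxyphenyl)propan-2-yl]oxy}-3-methoxycyclohexa-2,5-dien-1-one | COC1=C(O[C@H](C)Cc2cc(OC)c(OCc3ccccc3)c(OC)c2)C(=O)C=CC1 | intermediate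
20 | 2-{[(2R)-1-(4-(benzyloxy)-3,5-dimethoxyphenyl)propan-2-yl]oxy}-3-methoxyphenol | COc1cccc(O)c1O[C@H](C)Cc1cc(OC)c(OCc2ccccc2)c(OC)c1 | intermediate
21 | 2-{[(2R)-1-(4-(benzyloxy)-3,5-dimethoxyphenyl)propan-2-yl]oxy}-1,3-dimethoxybenzene | COc1cccc(OC)c1O[C@H](C)Cc1cc(OC)c(OCc2ccccc2)c(OC)c1 | intermediate
22 | 4-[(2R)-2-(2,6-dimethoxyphenoxy)propyl]-2,6-dimethoxyphenol | COc1cccc(OC)c1O[C@H](C)Cc1cc(OC)c(O)c(OC)c1 | intermediate
23 | ethyl (S)-lactate | CCOC(=O)[C@H](C)O | starting material
24 | ethyl (2R)-2-{4-[(2R)-2-(2,6-dimethoxyphenoxy)propyl]-2,6-dimethoxyphenoxy}propanoate | COc1cccc(OC)c1O[C@H](C)Cc1cc(OC)c(O[C@H](C)C(=O)OCC)c(OC)c1 | intermediate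
25 | (2R)-2-{4-[(2R)-2-(2,6-dimethoxyphenoxy)propyl]-2,6-dimethoxyphenoxy}-N-methoxy-N-methylpropanamide | COc1cccc(OC)c1O[C@H](C)Cc1cc(OC)c(O[C@H](C)C(=O)N(C)OC)c(OC)c1 | intermediate
26 | (3,4,5-trimethoxyphenyl)magnesium bromide | COc1cc([Mg]Br)cc(OC)c1OC | starting material
27 | (2R)-2-{4-[(2R)-2-(2,6-dimethoxyphenoxy)propyl]-2,6-dimethoxyphenoxy}-1-(3,4,5-trimethoxyphenyl)propan-1-one | COc1cccc(OC)c1O[C@H](C)Cc1cc(OC)c(O[C@H](C)C(=O)c2cc(OC)c(OC)c(OC)c2)c(OC)c1 | intermediate
28 | (1S,2R)-2-{4-[(2R)-2-(2,6-dimethoxyphenoxy)propyl]-2,6-dimethoxyphenoxy}-1-(3,4,5-trimethoxyphenyl)propan-1-ol | COc1cccc(OC)c1O[C@H](C)Cc1cc(OC)c(O[C@H](C)[C@@H](O)c2cc(OC)c(OC)c(OC)c2)c(OC)c1 | intermediate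
29 | (1S,2R)-2-{4-[(2R)-2-(2,6-dimethoxyphenoxy)propyl]-2,6-dimethoxyphenoxy}-1-(3,4,5-trimethoxyphenyl)propyl acetate | COc1cccc(OC)c1O[C@H](C)Cc1cc(OC)c(O[C@H](C)[C@@H](OC(C)=O)c2cc(OC)c(OC)c(OC)c2)c(OC)c1 | intermediate
30 | (1S,2R)-2-{4-[(2R)-2-(2,6-dimethoxy-4-(4,4,5,5-tetramethyl-1,3,2-dioxaborolan-2-yl)phenoxy)propyl]-2,6-dimethoxyphenoxy}-1-(3,4,5-trimethoxyphenyl)propyl acetate | CC1(C)OB(OC1(C)C)c1cc(OC)c(O[C@H](C)Cc2cc(OC)c(O[C@H](C)[C@@H](OC(C)=O)c3cc(OC)c(OC)c(OC)c3)c(OC)c2)c(OC)c1 | intermediate
31 | (E)-1-bromoprop-1-ene | C/C=C/Br | starting material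
32 | (1S,2R)-2-{4-[(2R)-2-{2,6-dimethoxy-4-[(E)-prop-1-en-1-yl]phenoxy}propyl]-2,6-dimethoxyphenoxy}-1-(3,4,5-trimethoxyphenyl)propyl acetate (CNP0157869.1) | C/C=C/c1cc(OC)c(O[C@H](C)Cc2cc(OC)c(O[C@H](C)[C@@H](OC(C)=O)c3cc(OC)c(OC)c(OC)c3)c(OC)c2)c(OC)c1 | target

Total step count: 17. Longest linear sequence: 17 steps (1 to 32); all other partners are bought.

Steps most likely to fail

Step 6. The vinyl ketone may be used up by a second Michael addition onto adduct 13 or by base-induced polymerisation before the ring closes, or the sequence may stall at 13 if the Claisen equilibrium is unfavourable. The fallback sets out from acid 7 and comes back at dione 16. It buys the carbon–carbon bond of the Michael addition ready-made and keeps only the ring-closing acylation. Acid 7 with oxalyl chloride and catalytic DMF in CH2Cl2 should give {[(2R)-1-(4-(benzyloxy)-3,5-dimethoxyphenyl)propan-2-yl]oxy}acetyl chloride F1. Negishi acylation of commercial 4-ethoxy-4-oxobutylzinc bromide with it (Pd(PPh3)4 cat., THF, 0 °C → rt) should give ethyl 6-{[(2R)-1-(4-(benzyloxy)-3,5-dimethoxyphenyl)propan-2-yl]oxy}-5-oxohexanoate F2. KOtBu in THF then closes the six-membered ring by the known Claisen cyclisation of 5-oxohexanoates to cyclohexane-1,3-diones, again at the alkoxy-bearing carbon, and acidification gives 16.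

Step 16. Borylation of the very electron-rich ring A in this large substrate may be slow. Borylation next to methoxy groups on rings B and C, or attack of iridium boryl and hydride species on the benzylic acetate, could then compete. The fallback sets out from Weinreb amide 25 and comes back at target 32. It moves the C–H functionalisation and the coupling to a stage with two arenes only and no acetate, and carries the alkene through the remaining known steps. Borylation of 25 under the step 16 conditions should give the ring A boronate of the Weinreb amide F3. Coupling with 31 under the step 17 conditions should give the propenyl Weinreb amide F4. Addition of 26 as in step 13 should give the propenyl ketone F5. Reduction with Zn(BH4)2 at low temperature, where the conjugated alkene is not expected to be hydroborated, should give the propenyl alcohol F6. Acetylation as in step 15 then gives 32.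

Step 14. The weakly basic, hindered aryloxy oxygen may chelate zinc incompletely, so that hydride delivery loses its facial preference and the threo (1R,2R) alcohol forms beside 28. The fallback sets out from ketone 27 and comes back at alcohol 28. It moves the stereocontrol from the substrate to a chiral catalyst: Noyori asymmetric transfer hydrogenation with RuCl(p-cymene)[(R,R)-TsDPEN] in HCO2H/Et3N and CH2Cl2 at rt. This catalyst places the aryl group of an aryl ketone next to its arene ligand and, for this substitution pattern, should deliver hydride to the face that gives (1S), whatever the chelation. This fallback makes no new compound (entry F0).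

Further compounds
F1 | step 6 | {[(2R)-1-(4-(benzyloxy)-3,5-dimethoxyphenyl)propan-2-yl]oxy}acetyl chloride | ClC(=O)CO[C@H](C)Cc1cc(OC)c(OCc2ccccc2)c(OC)c1
F2 | step 6 | ethyl 6-{[(2R)-1-(4-(benzyloxy)-3,5-dimethoxyphenyl)propan-2-yl]oxy}-5-oxohexanoate | CCOC(=O)CCCC(=O)CO[C@H](C)Cc1cc(OC)c(OCc2ccccc2)c(OC)c1
F3 | step 16 | (2R)-2-{4-[(2R)-2-(2,6-dimethoxy-4-(4,4,5,5-tetramethyl-1,3,2-dioxaborolan-2-yl)phenoxy)propyl]-2,6-dimethoxyphenoxy}-N-methoxy-N-methylpropanamide | CC1(C)OB(OC1(C)C)c1cc(OC)c(O[C@H](C)Cc2cc(OC)c(O[C@H](C)C(=O)N(C)OC)c(OC)c2)c(OC)c1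
F4 | step 16 | (2R)-2-{4-[(2R)-2-{2,6-dimethoxy-4-[(E)-prop-1-en-1-yl]phenoxy}propyl]-2,6-dimethoxyphenoxy}-N-methoxy-N-methylpropanamide | C/C=C/c1cc(OC)c(O[C@H](C)Cc2cc(OC)c(O[C@H](C)C(=O)N(C)OC)c(OC)c2)c(OC)c1
F5 | step 16 | (2R)-2-{4-[(2R)-2-{2,6-dimethoxy-4-[(E)-prop-1-en-1-yl]phenoxy}propyl]-2,6-dimethoxyphenoxy}-1-(3,4,5-trimethoxyphenyl)propan-1-one | C/C=C/c1cc(OC)c(O[C@H](C)Cc2cc(OC)c(O[C@H](C)C(=O)c3cc(OC)c(OC)c(OC)c3)c(OC)c2)c(OC)c1
F6 | step 16 | (1S,2R)-2-{4-[(2R)-2-{2,6-dimethoxy-4-[(E)-prop-1-en-1-yl]phenoxy}propyl]-2,6-dimethoxyphenoxy}-1-(3,4,5-trimethoxyphenyl)propan-1-ol | C/C=C/c1cc(OC)c(O[C@H](C)Cc2cc(OC)c(O[C@H](C)[C@@H](O)c3cc(OC)c(OC)c(OC)c3)c(OC)c2)c(OC)c1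
F0 | step 14 | none | none
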